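The numbers of this flask are made up; the rest is arithmetic.

Time is what to watch in this flask: how many half-lives of the electrophile fit into the run.

electrophile 0.050 M; nucleophile 0.0900 M; buffer base 0.150 M; buffer acid 0.0150 M; time 15 h

    protonated nucleophile ⇌ nucleophile + acid, settled at all times (K1 = 1.6 × 10⁻⁹ M)
    buffer acid ⇌ buffer base + acid, settled at all times (K2 = 5.0 × 10⁻¹⁰ M)
    electrophile + target → side product (k3 = 3.2 L mol⁻¹ h⁻¹)
    electrophile + nucleophile → acid + target + leaving group (k4 = 2.1 L mol⁻¹ h⁻¹)

- part of the electrophile that has reacted at 15 h
- pH of the solution at 15 h

- acid is the free proton; pH is minus the decimal logarithm of its molar concentration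
- percentages count the electrophile that a species holds: one side product counts as two
- run time (flask): 15 h

1. The electrophile in this flask leaves by two exits, with loss constant 2.1 L mol⁻¹ h⁻¹ × [nucleophile] + 3.2 L mol⁻¹ h⁻¹ × [target]; while that sum holds steady, its decay is pseudo-first-order.
2. The zero of the scale is the symmetric case, equal constants: a nucleophile turned into a target then leaves the sum unchanged.
3. Here a target counts 1.52 times as much as a nucleophile, which raises the sum, while protonation of the nucleophile and use of the target lower it. This reckoning takes the two effects to cancel and holds the sum at its starting value, 0.189 h⁻¹.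
4. Two times then remain: the run, 15 h, and the electrophile's half-life, ln(2) divided by that sum, 3.67 h.
5. The run is longer than the half-life and holds 4.09 of them, so this reckoning gives 94.1 % reacted. The pH is not reckoned here.

The forecast gives 94 % and pH 9.73, holding that “most of the nucleophile stays free”. The simulation gives 93.7 % reacted and pH 9.74.

At 7.50 h this flask reads nucleophile 61.3 % and target 42.5 %, so the exits carry 0.116 h⁻¹ and 0.0680 h⁻¹. Their sum, 0.184 h⁻¹, stands close to the starting 0.189 h⁻¹. The neighbouring flask has the same charges and is read at 6.0 h. That is 1.63 half-lives, which gives 67.8 % reacted. The neighbouring flask reads 67.7 %.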